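The data stem from a simulated flask with constants of no real substance; noise was put on by code.

3 questions stood before me on this flask, and behind them a single decision: whether to charge it as written, and when to sample it.

| setting | summer | autumn | flask |
|---|---|---|---|
| starting material | 10 mM | 10 mM | 10 mM |
| partner | 0.90 equiv | 0.90 equiv | 0.900 equiv |
| protic impurity | 0.50 mM | 0.75 mM | 1.00 mM |
| remark | run made earlier | run made earlier |  |
| time |  |  | 10 min |

| run | time / min | target / % |
|---|---|---|
| summer | 0.667 | 10 |
| summer | 1.00 | 14 |
| summer | 2.00 | 26 |
| summer | 3.00 | 25 |
| summer | 6.00 | 19 |
| summer | 10.0 | 12 |
| autumn | 0.667 | 10 |
| autumn | 1.00 | 17 |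
| autumn | 2.00 | 25 |
| autumn | 3.00 | 30 |
| autumn | 6.00 | 17 |
| autumn | 10.0 | 10 |

(readings scatter by 2 percentage points)

- time, not beyond 10 min, at which the flask holds most target
- the amount of target, in percent of the starting material charged, at that time
- the first time at which target reaches 7.8%, in the same percent, in min

- the earlier runs were read with a standard deviation of 2 percentage points

My working guess, which the readings could not prove, was that the protic impurity eats starting material one to one, as the limiting reagent of that side reaction. So I took the protic impurity charged over the starting material charged, 10.0% in the flask, and called it the lost share. The summer run's share was 5.00% and the autumn run's 7.50%. I read the summer peak as 26% at 2.00 min and the autumn peak as 30% at 3.00 min. Dividing each by what its share leaves and averaging gave 29.9% of target per usable starting material. The flask should therefore peak near 26.9%, somewhere between those two times. Both runs read 10% at 0.667 min, and that straight rise reaches 7.8% at 0.520 min. The lost share priced the impurity at 3 points of target, and a single reading scatters by 2 points. I left the charge as written and planned to watch the window between those peak readings.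

The forecast, higher and later than my peak, gave 33% at 3.6 min and 0.52 min for the level, reasoning that “the impurity holds off the destruction of target”.

The flask gave 25.9% at 2.67 min, and target reached the level at 0.588 min.

    target ⇌ isomer of the product (K = 0.680, k = 0.110 s⁻¹)
    starting material + protic impurity → quenched substrate (k = 360 M⁻¹ s⁻¹)
    partner → second intermediate (k = 0.0340 s⁻¹)
    starting material → open intermediate (k = 0.0560 s⁻¹)
    open intermediate + second intermediate → target (k = 1.90 M⁻¹ s⁻¹)
    target → over-reaction product (k = 0.00620 s⁻¹)

At 1.00 min the flask held quenched substrate at 10.0% and protic impurity at 0%, and the quenched substrate stood at the lost share. The neighbouring flask was charged with 17 mM of starting material, which put the protic impurity at 0.0588 equiv. Its lost share was 5.88%, and the same reckoning gave 28.1% of target at the peak. That flask held quenched substrate at 5.88% at 10.0 min, and its most target was 30.1%.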